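**Plan**

- Cuts, in retrosynthetic order: the methyl ester and the MOM ether on O7 (unmasking); the C3–C3a bond together with the C–OH bond of the CH2OH group (one radical step); the O1–C2 ether bond (allylic etherification); the acrylate C=C bond (Wittig).
- Forward: ring A comes from 5-iodovanillin (demethylation, 3-O-MOM through the dianion, Wittig) and ring B from methyl 3,4-dimethoxycinnamate (reduction, carbonate). The two are joined at O1–C2, and the dihydrofuran ring, the only ring made, closes in the radical step.
- Stereochemistry: C2 (R) is set by the chiral phosphoramidite ligand in the Ir-catalysed etherification; C3 (S) follows from C2 by 1,2-induction in the 5-exo transition state (2,3-trans).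
- Enabling feature (numbering O1, C2, C3, C3a to C7a, ring A = benzo ring, ring B = dimethoxyphenyl): C3 bears CH2OH and is bonded to ring A at C3a, ortho to O1. This is the pattern left when a C3a aryl radical closes 5-exo onto the vinyl group of an O1–C2 allyl ether and the exocyclic radical takes up O2.

Key step: step 7

Assumption: L is O,O'-(1,1'-binaphthalene-2,2'-diyl) N,N-bis(1-phenylethyl)phosphoramidite, and its (Ra,Rc,Rc) enantiomer is taken to give the (R)-configured branched aryl ether; if the sense of induction is the reverse, the (Sa,Sc,Sc) ligand is used and nothing else changes.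

**Route**

Step 1
Reactants: 1 5-iodovanillin (4-hydroxy-3-iodo-5-methoxybenzaldehyde)
Product: 2 3,4-dihydroxy-5-iodobenzaldehyde
Conditions: AlCl3 (1.1 equiv), pyridine (4.4 equiv), CH2Cl2, reflux; then 2 M HCl
Reagents that add atoms: none
Why: Lewis acid cleavage of a guaiacol methyl ether, in which AlCl3 chelates the 4-oxygen and the neighbouring methoxy oxygen and chloride or pyridine removes the methyl group by SN2 attack, a demethylation known for 5-iodovanillin that leaves the aldehyde and the aryl iodide intact.

Step 2
Reactants: 2 3,4-dihydroxy-5-iodobenzaldehyde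
Product: 4 4-hydroxy-3-iodo-5-(methoxymethoxy)benzaldehyde, via disodium catecholate 3 (not isolated)
Conditions: NaH (2.1 equiv), DMF, 0 °C; then MOMCl (1.0 equiv), −20 to 0 °C; aq. NH4Cl
Reagents that add atoms: chloromethyl methyl ether (MOMCl), COCCl
Why: Regioselective Williamson etherification through the catechol dianion, in which the 4-oxide is delocalised into the para-formyl group and crowded by the iodine, so that the more basic, less hindered 3-oxide should take the single equivalent of MOMCl, in line with the known 3-O-alkylation of 3,4-dihydroxybenzaldehyde via its dianion.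

Step 3
Reactants: 4 4-hydroxy-3-iodo-5-(methoxymethoxy)benzaldehyde; 5 methyl (triphenylphosphoranylidene)acetate
Product: 6 methyl (E)-3-[4-hydroxy-3-iodo-5-(methoxymethoxy)phenyl]prop-2-enoate
Conditions: 5 (2 equiv), toluene, 90 °C
Reagents that add atoms: none
Why: Wittig olefination with an ester-stabilised ylide, which tolerates a free phenol when used in excess and gives the (E)-alkene as is general for this ylide class, while the MOM ether and the aryl iodide are inert.

Step 4
Reactants: 7 methyl (E)-3-(3,4-dimethoxyphenyl)prop-2-enoate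
Product: 8 (E)-3-(3,4-dimethoxyphenyl)prop-2-en-1-ol
Conditions: i-Bu2AlH (2.3 equiv), CH2Cl2, −78 to 0 °C; aq. potassium sodium tartrate
Reagents that add atoms: none
Why: 1,2-Reduction of a conjugated ester with i-Bu2AlH stops at the allylic alcohol and leaves the (E) double bond and the aryl methyl ethers untouched.

Step 5
Reactants: 8 (E)-3-(3,4-dimethoxyphenyl)prop-2-en-1-ol
Product: 9 (E)-3-(3,4-dimethoxyphenyl)prop-2-enyl methyl carbonate
Conditions: ClCO2Me, pyridine, CH2Cl2, 0 °C
Reagents that add atoms: methyl chloroformate, COC(=O)Cl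
Why: Acylation of the primary allylic alcohol with a chloroformate under pyridine (nucleophilic catalysis) installs the carbonate leaving group needed for metal-catalysed allylic substitution.

Step 6
Reactants: 6 methyl (E)-3-[4-hydroxy-3-iodo-5-(methoxymethoxy)phenyl]prop-2-enoate; 9 (E)-3-(3,4-dimethoxyphenyl)prop-2-enyl methyl carbonate
Product: 11 methyl (E)-3-{4-[(1R)-1-(3,4-dimethoxyphenyl)prop-2-enyloxy]-3-iodo-5-(methoxymethoxy)phenyl}prop-2-enoate, via lithium aryloxide 10 (not isolated)
Conditions: 6, LiN(SiMe3)2 (1.0 equiv), THF, 0 °C; then 9, [Ir(cod)Cl]2 (2 mol %), (Ra,Rc,Rc)-L (4 mol %), THF, 25 to 50 °C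
Reagents that add atoms: none
Why: Ir-catalysed asymmetric allylic etherification of an aryloxide with a cinnamyl-type carbonate, in which the catalyst formed from [Ir(cod)Cl]2 and L ionises 9 to an allyl–Ir intermediate, the aryloxide attacks the aryl-substituted terminus (branched selectivity) on the face fixed by the ligand and so sets the (R) centre that becomes C2, and the MOM ether ensures that only the 4-oxygen can act as nucleophile.

Step 7
Reactants: 11 methyl (E)-3-{4-[(1R)-1-(3,4-dimethoxyphenyl)prop-2-enyloxy]-3-iodo-5-(methoxymethoxy)phenyl}prop-2-enoate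
Product: 13 methyl (E)-3-[(2R,3S)-2-(3,4-dimethoxyphenyl)-3-(hydroxymethyl)-7-(methoxymethoxy)-2,3-dihydro-1-benzofuran-5-yl]prop-2-enoate, via primary hydroperoxide 12 (not isolated)
Conditions: Bu3SnH (2.5 equiv, syringe pump), Et3B (0.3 equiv, in portions), dry air, toluene (0.01 M), 0 °C to rt; then PPh3
Reagents that add atoms: dioxygen (from air), O=O
Why: Et3B and O2 start a chain in which Bu3Sn• abstracts iodine from 11 to give the C3a aryl radical, this radical adds to the internal carbon of the vinyl group (C3–C3a bond), the primary radical on the exocyclic carbon combines with O2, and Bu3SnH reduces the peroxyl radical to hydroperoxide 12, which PPh3 then reduces to the alcohol. The closest known reaction type is the oxygenative radical cyclisation of 2-iodophenyl allyl ethers with Bu3SnH under air, which gives 3-(hydroxymethyl)-2,3-dihydrobenzofurans. The dihydrofuran ring closes in the 5-exo-trig mode, the 6-endo alternative being slower for stereoelectronic reasons. The new C3 centre is controlled by C2: in the chair-like transition state the 3,4-dimethoxyphenyl group on C2 lies pseudo-equatorial, so the CH2 radical ends up trans to it and the product is (2R,3S), while no bond at C2 is touched. The step needs chemoselectivity, namely ring closure before the aryl radical meets Bu3SnH or O2 and O2 capture before the primary radical is reduced; the very fast closure of 2-(allyloxy)phenyl radicals, high dilution, slow addition of Bu3SnH and air saturation should secure it. The substrate helps as well: the iodine is the only radical precursor, both positions ortho to the ether oxygen are substituted so no Claisen rearrangement can compete, and the phenol is masked as a MOM ether so that it cannot quench peroxyl radicals.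

Step 8
Reactants: 13 methyl (E)-3-[(2R,3S)-2-(3,4-dimethoxyphenyl)-3-(hydroxymethyl)-7-(methoxymethoxy)-2,3-dihydro-1-benzofuran-5-yl]prop-2-enoate
Product: 14 methyl (E)-3-[(2R,3S)-2-(3,4-dimethoxyphenyl)-7-hydroxy-3-(hydroxymethyl)-2,3-dihydro-1-benzofuran-5-yl]prop-2-enoate
Conditions: conc. HCl (5 equiv), MeOH, 40 °C
Reagents that add atoms: none
Why: Acid-catalysed acetal cleavage (MOM removal) by transacetalisation to methanol frees the 7-OH, the methyl ester can only undergo degenerate exchange in MeOH, and the stereocentres should hold, since C3 is untouched and any reversible C2–O1 ionisation would reclose trans to it.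

Step 9
Reactants: 14 methyl (E)-3-[(2R,3S)-2-(3,4-dimethoxyphenyl)-7-hydroxy-3-(hydroxymethyl)-2,3-dihydro-1-benzofuran-5-yl]prop-2-enoate
Product: 16 (E)-3-[(2R,3S)-2-(3,4-dimethoxyphenyl)-7-hydroxy-3-(hydroxymethyl)-2,3-dihydro-1-benzofuran-5-yl]prop-2-enoic acid, via dilithium salt 15 (not isolated)
Conditions: LiOH·H2O (4 equiv), THF/MeOH/H2O, rt; then 1 M HCl to pH 3
Reagents that add atoms: lithium hydroxide, [Li+].[OH-]
Why: Saponification (BAc2 ester hydrolysis) with LiOH followed by acidification of dilithium salt 15 gives the free acid and phenol, and neither C2–H nor C3–H is acidic enough to epimerise under these conditions.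

**Compound list**

1 | 5-iodovanillin (4-hydroxy-3-iodo-5-methoxybenzaldehyde) | COc1cc(C=O)cc(I)c1O | starting material
2 | 3,4-dihydroxy-5-iodobenzaldehyde | O=Cc1cc(O)c(O)c(I)c1 | intermediate
3 | disodium 5-formyl-3-iodobenzene-1,2-diolate (formed in the flask) | [Na+].[Na+].[O-]c1cc(C=O)cc(I)c1[O-] | intermediate
4 | 4-hydroxy-3-iodo-5-(methoxymethoxy)benzaldehyde | COCOc1cc(C=O)cc(I)c1O | intermediate
5 | methyl (triphenylphosphoranylidene)acetate | COC(=O)C=P(c1ccccc1)(c1ccccc1)c1ccccc1 | starting material
6 | methyl (E)-3-[4-hydroxy-3-iodo-5-(methoxymethoxy)phenyl]prop-2-enoate | COCOc1cc(/C=C/C(=O)OC)cc(I)c1O | intermediate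
7 | methyl (E)-3-(3,4-dimethoxyphenyl)prop-2-enoate | COc1ccc(/C=C/C(=O)OC)cc1OC | starting material
8 | (E)-3-(3,4-dimethoxyphenyl)prop-2-en-1-ol | COc1ccc(/C=C/CO)cc1OC | intermediate
9 | (E)-3-(3,4-dimethoxyphenyl)prop-2-enyl methyl carbonate | COc1ccc(/C=C/COC(=O)OC)cc1OC | intermediate
10 | lithium 2-iodo-4-[(E)-3-methoxy-3-oxoprop-1-enyl]-6-(methoxymethoxy)phenolate (formed in the flask) | [Li+].COCOc1cc(/C=C/C(=O)OC)cc(I)c1[O-] | intermediate
11 | methyl (E)-3-{4-[(1R)-1-(3,4-dimethoxyphenyl)prop-2-enyloxy]-3-iodo-5-(methoxymethoxy)phenyl}prop-2-enoate | COc1ccc([C@@H](C=C)Oc2c(I)cc(/C=C/C(=O)OC)cc2OCOC)cc1OC | intermediate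
12 | methyl (E)-3-[(2R,3S)-2-(3,4-dimethoxyphenyl)-3-(hydroperoxymethyl)-7-(methoxymethoxy)-2,3-dihydro-1-benzofuran-5-yl]prop-2-enoate (formed in the flask) | COc1ccc([C@@H]2Oc3c(OCOC)cc(/C=C/C(=O)OC)cc3[C@H]2COO)cc1OC | intermediate
13 | methyl (E)-3-[(2R,3S)-2-(3,4-dimethoxyphenyl)-3-(hydroxymethyl)-7-(methoxymethoxy)-2,3-dihydro-1-benzofuran-5-yl]prop-2-enoate | COc1ccc([C@@H]2Oc3c(OCOC)cc(/C=C/C(=O)OC)cc3[C@H]2CO)cc1OC | intermediate
14 | methyl (E)-3-[(2R,3S)-2-(3,4-dimethoxyphenyl)-7-hydroxy-3-(hydroxymethyl)-2,3-dihydro-1-benzofuran-5-yl]prop-2-enoate | COc1ccc([C@@H]2Oc3c(O)cc(/C=C/C(=O)OC)cc3[C@H]2CO)cc1OC | intermediate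
15 | dilithium (E)-3-[(2R,3S)-2-(3,4-dimethoxyphenyl)-3-(hydroxymethyl)-7-oxido-2,3-dihydro-1-benzofuran-5-yl]prop-2-enoate (formed in the flask) | [Li+].[Li+].COc1ccc([C@@H]2Oc3c([O-])cc(/C=C/C(=O)[O-])cc3[C@H]2CO)cc1OC | intermediate
16 | (E)-3-[(2R,3S)-2-(3,4-dimethoxyphenyl)-7-hydroxy-3-(hydroxymethyl)-2,3-dihydro-1-benzofuran-5-yl]prop-2-enoic acid | COc1ccc([C@@H]2Oc3c(O)cc(/C=C/C(=O)O)cc3[C@H]2CO)cc1OC | target

**Count**

Total steps: 9. Longest linear sequence: 7 steps (steps 1, 2, 3, 6, 7, 8, 9 from 5-iodovanillin); steps 4 and 5 form the side branch.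

**Steps most likely to fail**

Step 6. The aryloxide is doubly ortho-substituted and, with its para-acrylate and ortho-iodine, a good leaving group, while the 3,4-dimethoxyphenyl group stabilises the allyl cation. The nucleophilic attack may therefore be slow, and the branched ether, once formed, may re-ionise at the metal, which would erode the enantiomeric purity and let the product drift towards the linear ether. The fallback sets out from 6 and comes back at 11. It forms the ether bond without a metal–allyl intermediate and takes the absolute configuration from a resolution. Commercial 3,4-dimethoxybenzaldehyde and CH2=CHMgBr in THF should give racemic 1-(3,4-dimethoxyphenyl)prop-2-en-1-ol F1. A Mitsunobu reaction of F1 with phenol 6 (PPh3, diisopropyl azodicarboxylate, THF, 0 °C) should then give, by SN2 displacement at the oxyphosphonium centre, racemic methyl (E)-3-{4-[1-(3,4-dimethoxyphenyl)prop-2-enyloxy]-3-iodo-5-(methoxymethoxy)phenyl}prop-2-enoate F2. Preparative chromatography on a chiral stationary phase separates 11 from its mirror image, methyl (E)-3-{4-[(1S)-1-(3,4-dimethoxyphenyl)prop-2-enyloxy]-3-iodo-5-(methoxymethoxy)phenyl}prop-2-enoate F3, which is set aside.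

Step 7. Three processes may compete: reduction of the primary radical by Bu3SnH before it captures O2 (loss of the hydroxyl group), consumption of Bu3SnH by O2 with stalling of the chain, and incomplete trans selectivity in the flattened transition state. Any cis isomer has to be removed before step 8, because acid-mediated epimerisation at C2 would carry it into the enantiomeric trans series. The fallback sets out from 11 and comes back at 13, and replaces O2 by a persistent radical trap followed by a separate reductive cleavage. Treatment of 11 with Bu3SnH and excess TEMPO in toluene at 70 °C should give, after the same 5-exo closure, the alkoxyamine methyl (E)-3-[(2R,3S)-2-(3,4-dimethoxyphenyl)-7-(methoxymethoxy)-3-{[(2,2,6,6-tetramethylpiperidin-1-yl)oxy]methyl}-2,3-dihydro-1-benzofuran-5-yl]prop-2-enoate F4. Cleavage of the N–O bond of F4 with Zn in AcOH/THF/H2O then gives 13.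

Step 2. Site selectivity between the two oxide centres of the dianion may be incomplete, and over-alkylation to the bis-MOM ether may occur. The fallback sets out from 2 and comes back at 4, and replaces the dianion differentiation by a protect–protect–deprotect sequence that relies on the higher acidity of the 4-OH. Alkylation of the monoanion of 2 (4-methoxybenzyl chloride, NaHCO3, NaI, DMF, 40 °C) should give 3-hydroxy-5-iodo-4-[(4-methoxyphenyl)methoxy]benzaldehyde F5. Capping of the remaining 3-OH (MOMCl, i-Pr2NEt, CH2Cl2) should give 3-iodo-4-[(4-methoxyphenyl)methoxy]-5-(methoxymethoxy)benzaldehyde F6. Oxidative removal of the 4-methoxybenzyl group from F6 (DDQ, CH2Cl2/H2O) then gives 4.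

**Further compounds**

F1 | step 6 | racemic 1-(3,4-dimethoxyphenyl)prop-2-en-1-ol | COc1ccc(C(O)C=C)cc1OC
F2 | step 6 | racemic methyl (E)-3-{4-[1-(3,4-dimethoxyphenyl)prop-2-enyloxy]-3-iodo-5-(methoxymethoxy)phenyl}prop-2-enoate | COc1ccc(C(C=C)Oc2c(I)cc(/C=C/C(=O)OC)cc2OCOC)cc1OC
F3 | step 6 | methyl (E)-3-{4-[(1S)-1-(3,4-dimethoxyphenyl)prop-2-enyloxy]-3-iodo-5-(methoxymethoxy)phenyl}prop-2-enoate | COc1ccc([C@H](C=C)Oc2c(I)cc(/C=C/C(=O)OC)cc2OCOC)cc1OC
F4 | step 7 | methyl (E)-3-[(2R,3S)-2-(3,4-dimethoxyphenyl)-7-(methoxymethoxy)-3-{[(2,2,6,6-tetramethylpiperidin-1-yl)oxy]methyl}-2,3-dihydro-1-benzofuran-5-yl]prop-2-enoate | COc1ccc([C@@H]2Oc3c(OCOC)cc(/C=C/C(=O)OC)cc3[C@H]2CON4C(C)(C)CCCC4(C)C)cc1OC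
F5 | step 2 | 3-hydroxy-5-iodo-4-[(4-methoxyphenyl)methoxy]benzaldehyde | COc1ccc(COc2c(O)cc(C=O)cc2I)cc1
F6 | step 2 | 3-iodo-4-[(4-methoxyphenyl)methoxy]-5-(methoxymethoxy)benzaldehyde | COCOc1cc(C=O)cc(I)c1OCc1ccc(OC)cc1
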